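**Strategy.** Lupulone's six-membered β-triketone ring (target numbering: ring carbonyl C1, prenylated C2, hydroxylated C3, acylated C4, hydroxylated C5, gem-diprenyl C6) is a disguised polyketide: C5–C6 is a doubly prenylated acetate unit, C1–C4 an acetoacetyl unit. The route therefore unites the lithium enolate of methyl 2,2-diprenylacetate with diketene. In one flask the fully substituted carbon C6 is acylated by the lactone carbonyl (bond C6–C1) and the released acetoacetyl carbanion closes onto the ester (bond C4–C5), a biomimetic Claisen cyclisation giving 2,2-diprenylcyclohexane-1,3,5-trione. Its two equivalent ring methylenes are then C-acylated with the isovaleryl group and C-prenylated.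

Key step: step 3

Remark: lupulone has no stereocentre (C6 carries two identical prenyl groups). It and the ring intermediates 9 and 12 are each drawn as one tautomer of a rapidly equilibrating enol/keto set.

**Step 1**
Reactants: 1 dimethyl malonate; 2 prenyl bromide (1-bromo-3-methylbut-2-ene)
Product: 4 dimethyl 2,2-bis(3-methylbut-2-en-1-yl)malonate, via dimethyl 2-(3-methylbut-2-en-1-yl)malonate 3 (not isolated)
Conditions: NaH (2.3 equiv), 2 (2.3 equiv), THF/DMF, 0 °C to rt
Reagents that add atoms: none
Why: Twofold SN2 alkylation of the malonate anion (malonic ester synthesis) with a primary allylic bromide should give the linear prenyl groups; no stereocentre is formed.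

**Step 2**
Reactants: 4 dimethyl 2,2-bis(3-methylbut-2-en-1-yl)malonate
Product: 5 methyl 5-methyl-2-(3-methylbut-2-en-1-yl)hex-4-enoate (methyl 2,2-diprenylacetate)
Conditions: LiCl, H2O (2 equiv), DMSO, 160 °C
Reagents that add atoms: none
Why: Krapcho dealkoxycarbonylation: chloride demethylates one ester, the carboxylate loses CO2 and water protonates the ester enolate; the neutral conditions should leave the trisubstituted alkenes untouched.

**Step 3**
Reactants: 5 methyl 5-methyl-2-(3-methylbut-2-en-1-yl)hex-4-enoate; 6 diketene (4-methylideneoxetan-2-one)
Product: 9 gem-diprenyl trione (2,2-bis(3-methylbut-2-en-1-yl)cyclohexane-1,3,5-trione), via ester lithium enolate 7 (not isolated), via acyclic diketo ester lithium enolate 8 (not isolated)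
Conditions: LiN(iPr)2 (1.05 equiv), THF, −78 °C; diketene (1.1 equiv), −78 to −40 °C; then LiN(iPr)2 (2.2 equiv), −78 to 0 °C; cold dilute aq. HCl
Reagents that add atoms: none
Why: The tetrasubstituted lithium enolate 7 adds through carbon to the strained lactone carbonyl of diketene (acyl–oxygen cleavage), which forms the bond from the gem-diprenyl carbon C6 to C1 and releases the acetoacetyl chain as enolate 8; the further LiN(iPr)2 turns 8 into the 1,3-diketone dianion, whose terminal carbon (the former exocyclic methylene, C4) attacks the ester carbon C5 and expels methoxide. The closest known reaction types are the diketene annulation of lithium enolates (C-acetoacetylation followed by ring closure through the acetoacetyl enolate) and the Harris-type Claisen cyclisation of diketo ester dianions, which mirrors how the polyketide synthase closes the phloroglucinol ring. The six-membered ring closes in a 6-exo-trig Claisen (Dieckmann-type) acyl substitution. No stereocentre is formed because C6 carries two identical prenyl groups. The step needs C- over O-acylation of 7 and addition in place of proton abstraction from diketene, which the lithium enolate in THF at −78 °C should favour, and it needs ring closure through carbon and not oxygen, which the dianion secures because its terminal carbanion is far more nucleophilic than the enolate oxygens. Retro-Claisen cleavage at the non-enolisable C6 should be held back because the C1 carbonyl stays masked as an enolate until the product trione is deprotonated.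

**Step 4**
Reactants: 9 2,2-bis(3-methylbut-2-en-1-yl)cyclohexane-1,3,5-trione; 10 isovaleric acid (3-methylbutanoic acid)
Product: 12 3,5-dihydroxy-4-(3-methylbutanoyl)-6,6-bis(3-methylbut-2-en-1-yl)cyclohexa-2,4-dien-1-one, via enol ester 11 (not isolated)
Conditions: DCC (1.1 equiv), DMAP (0.3 equiv), CH2Cl2, 0 °C to rt
Reagents that add atoms: none
Why: Steglich O-acylation of the enolised trione followed by DMAP-mediated O-to-C acyl migration (Fries-type rearrangement of the enol ester), the standard way to 2-acylcyclohexane-1,3-diones; the two ring methylenes are equivalent by symmetry, so one C-acyl product is expected, and its acidity should disfavour a second acylation.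

**Step 5**
Reactants: 12 3,5-dihydroxy-4-(3-methylbutanoyl)-6,6-bis(3-methylbut-2-en-1-yl)cyclohexa-2,4-dien-1-one; 2 prenyl bromide
Product: 13 lupulone
Conditions: NaOMe (2 equiv), MeOH, −10 to 0 °C; 2 (1.1 equiv); then cold dilute aq. HCl
Reagents that add atoms: none
Why: C-alkylation of the ambident β-triketone anion at its only unsubstituted ring carbon (C2), the classical prenylation of dearomatised acylphloroglucinols; the protic solvent should favour C- over O-alkylation, and SN2 at the primary allylic carbon keeps the prenyl group linear.

**Compound list**
1 | dimethyl malonate | COC(=O)CC(=O)OC | starting material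
2 | prenyl bromide (1-bromo-3-methylbut-2-ene) | CC(C)=CCBr | starting material
3 | dimethyl 2-(3-methylbut-2-en-1-yl)malonate | COC(=O)C(CC=C(C)C)C(=O)OC | intermediate
4 | dimethyl 2,2-bis(3-methylbut-2-en-1-yl)malonate | COC(=O)C(CC=C(C)C)(CC=C(C)C)C(=O)OC | intermediate
5 | methyl 5-methyl-2-(3-methylbut-2-en-1-yl)hex-4-enoate | COC(=O)C(CC=C(C)C)CC=C(C)C | intermediate
6 | diketene (4-methylideneoxetan-2-one) | C=C1CC(=O)O1 | starting material
7 | lithium enolate of ester 5 | [Li+].COC([O-])=C(CC=C(C)C)CC=C(C)C | intermediate
8 | lithium enolate of methyl 2,2-bis(3-methylbut-2-en-1-yl)-3,5-dioxohexanoate | [Li+].COC(=O)C(CC=C(C)C)(CC=C(C)C)C(=O)C=C(C)[O-] | intermediate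
9 | 2,2-bis(3-methylbut-2-en-1-yl)cyclohexane-1,3,5-trione | O=C1CC(=O)CC(=O)C1(CC=C(C)C)CC=C(C)C | intermediate
10 | isovaleric acid (3-methylbutanoic acid) | CC(C)CC(=O)O | starting material
11 | 4,4-bis(3-methylbut-2-en-1-yl)-3,5-dioxocyclohex-1-en-1-yl 3-methylbutanoate (enol ester) | CC(C)CC(=O)OC1=CC(=O)C(CC=C(C)C)(CC=C(C)C)C(=O)C1 | intermediate
12 | 3,5-dihydroxy-4-(3-methylbutanoyl)-6,6-bis(3-methylbut-2-en-1-yl)cyclohexa-2,4-dien-1-one | O=C1C=C(O)C(C(=O)CC(C)C)=C(O)C1(CC=C(C)C)CC=C(C)C | intermediate
13 | lupulone, 3,5-dihydroxy-4-(3-methylbutanoyl)-2,6,6-tris(3-methylbut-2-en-1-yl)cyclohexa-2,4-dien-1-one | CC(C)=CCC1=C(O)C(C(=O)CC(C)C)=C(O)C(CC=C(C)C)(CC=C(C)C)C1=O | target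

**Step count.** Total steps: 5. Longest linear sequence: 5 steps (1 to 13).

**Steps most likely to fail**

Step 3. The first stage may fail by proton abstraction from diketene or O-acylation of the hindered enolate. The second stage may fail by ring closure through an enolate oxygen (enol lactone formation) or by retro-Claisen cleavage at the quaternary carbon. The fallback builds the same chain by stepwise Claisen chemistry; it sets out from 5 and comes back at 9.
- Ester 5 is deprotonated with LiN(iPr)2 in THF at −78 °C and C-acetylated with acetyl chloride to give methyl 2-acetyl-5-methyl-2-(3-methylbut-2-en-1-yl)hex-4-enoate F1.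
- The methyl ketone of F1, its only enolisable site, is deprotonated with LiN(iPr)2 (2.2 equiv) at −78 °C and acylated with N-methoxy-N-methylacetamide to give methyl 2,2-bis(3-methylbut-2-en-1-yl)-3,5-dioxohexanoate F2, which is isolated.
- F2 is converted into its 1,3-diketone dianion with LiN(iPr)2 (2.2 equiv) in THF, −78 to 0 °C; the terminal carbanion should close onto the ester to give 9.

Step 5. The ambident anion may be alkylated at oxygen, a second prenyl group may enter at the same carbon, and prenyl bromide may be consumed by solvolysis. The fallback replaces the SN2 alkylation by a Tsuji–Trost allylation; it sets out from 12 and comes back at 13 and makes no compound outside the list (F0).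
- Compound 12 is treated with tert-butyl 3-methylbut-2-en-1-yl carbonate (CC(C)=CCOC(=O)OC(C)(C)C) and catalytic Pd(PPh3)4 (zerovalent palladium) in THF at rt.
- The soft triketone anion should attack the prenyl-palladium cation at the unsubstituted terminus.
- O-allylated material can re-ionise under the catalyst, so the C-prenyl product 13 should accumulate.

Step 4. The O-to-C acyl migration may stall at the enol ester, or both ring methylenes may be acylated. The fallback makes the C–C bond by nitrile oxide addition and unmasks the acyl group later; it sets out from 9 and comes back at 12.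
- Trione 9 reacts with the nitrile oxide generated from N-hydroxy-3-methylbutanimidoyl chloride (CC(C)CC(Cl)=NO) and Et3N in CH2Cl2 to give the fused isoxazole 3-(2-methylpropyl)-5,5-bis(3-methylbut-2-en-1-yl)-1,2-benzoxazole-4,6(5H,7H)-dione F3.
- Reductive N–O cleavage with Mo(CO)6 in MeCN/H2O at reflux, which spares the alkenes, gives the enaminone 4-(1-amino-3-methylbutylidene)-2,2-bis(3-methylbut-2-en-1-yl)cyclohexane-1,3,5-trione F4.
- Hydrolysis of F4 with aq. NaOH in EtOH, then acidification, should give 12.

**Further compounds**
F1 | step 3 | methyl 2-acetyl-5-methyl-2-(3-methylbut-2-en-1-yl)hex-4-enoate | COC(=O)C(CC=C(C)C)(CC=C(C)C)C(C)=O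
F2 | step 3 | methyl 2,2-bis(3-methylbut-2-en-1-yl)-3,5-dioxohexanoate | COC(=O)C(CC=C(C)C)(CC=C(C)C)C(=O)CC(C)=O
F0 | step 5 | none | none
F3 | step 4 | 3-(2-methylpropyl)-5,5-bis(3-methylbut-2-en-1-yl)-1,2-benzoxazole-4,6(5H,7H)-dione | CC(C)Cc1noc2CC(=O)C(CC=C(C)C)(CC=C(C)C)C(=O)c12
F4 | step 4 | 4-(1-amino-3-methylbutylidene)-2,2-bis(3-methylbut-2-en-1-yl)cyclohexane-1,3,5-trione | CC(C)CC(N)=C1C(=O)CC(=O)C(CC=C(C)C)(CC=C(C)C)C1=O
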